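Atom numbering used throughout: ring O1–O2–C3–C4–C5; C3 carries CH3 and the arm C2'H2–C1'O2H; C5 carries CH3 and the chain C6–C17 (methyl on C7, E alkenes at C12=C13 and C16=C17, phenyl on C17). The target is 2-[(3R,5R)-3,5-dimethyl-5-[(2R,7E,11E)-2-methyl-12-phenyldodeca-7,11-dien-1-yl]-1,2-dioxolan-3-yl]acetic acid (27).

## The problem

The target is a 3,3,5,5-tetrasubstituted 1,2-dioxolane whose two ring carbons are quaternary stereocentres (C3 and C5, both R) with the acetic acid arm and the long chain cis to each other. A third stereocentre, C7 (R), sits in the chain, separated from C5 by the methylene C6. It is too far from the ring and too flexibly attached to control the ring centres or to be controlled by them, so it needs reagent control of its own. The O–O bond excludes catalytic hydrogenation, low-valent metals, free phosphines in excess, strong hydride donors and carbon radicals placed β or γ to the peroxide. The C1' carboxyl lies β to the peroxide oxygen on C3, so any enolate at C2' can expel the peroxide (retro-oxa-Michael); strong base has to be kept away from this unit. The two E alkenes, one of them a styrene, would not survive any alkene reduction, so every reduction of a carbon–carbon double bond must be finished before they are introduced. The structural feature that opens a short stereocontrolled entry is that C3 and C5 differ only in their arms and that these arms are cis. Joining C1' to C6 gives a bicyclic ketone, 8, with a mirror plane through C4, C1' and the midpoint of O1–O2. A ring of this kind can only close cis, and a meso compound can be desymmetrised by an enzyme.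

## Retrosynthesis

**C12=C13.** The acid 27 is taken back to its methyl ester 25, and 25 is cut at the C12=C13 double bond into aldehyde 20 and the phenyltetrazolyl sulfone 23 (Julia–Kocienski olefination). The neighbouring cut at C16=C17 would need a cinnamyl-type partner and would leave a second alkene to build, whereas the styrene already exists in commercial (4E)-5-phenylpent-4-en-1-ol 21. Cross-metathesis at C12=C13 would be statistical and would involve the styrene. Aldehyde 20 contains no carbon–carbon double bond, so everything before it may use alkene reduction. The forward step must be E-selective and must not expose the β-peroxy ester to free amide base.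

**C8–C9.** Aldehyde 20 is traced through acetal 19 to alkene 18, which is cut at C8=C9 into the α-methyl aldehyde 14 and the four-carbon phosphonium salt 16 (C9–C12, C12 masked as a dioxolane acetal; from chloride 15). A direct sp3–sp3 coupling at C8–C9 would need organocopper or organomagnesium reagents that attack peroxides. The olefination route needs only diimide afterwards, the one alkene reductant known to leave O–O bonds alone. The geometry of C8=C9 is irrelevant. The forward Wittig step must be fast and cold enough not to epimerise C7.

**C7 and C6=C7.** Aldehyde 14 comes from the (E)-2-methyl enal 13 by enzymatic conjugate reduction, and 13 from aldehyde 11 and the stabilised ylide 12. Setting C7 by alkylation of an enolate would need a strong base next to the β-peroxy ester and several auxiliary steps; metal-catalysed asymmetric hydrogenation is closed by the peroxide. An ene-reductase delivers hydride to C6 and a proton to C7 under neutral conditions and sets C7 independently of the ring. The precursor 11 has only the two ring stereocentres. The forward reduction must be enantioselective and fast enough to outrun racemisation of the α-methyl aldehyde.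

**Desymmetrisation.** Aldehyde 11 is the oxidation product of hydroxy ester 10, which is the methanolysis product of lactone 9, and 9 is the Baeyer–Villiger product of the meso ketone 8. Oxygen insertion into one of the two enantiotopic C1'–CH2 bonds fixes the absolute configuration of C3 and C5. It also leaves C1' as the carboxyl carbon on C2' and turns C6 into a CH2O group ready for oxidation. A chemical peracid would give the racemate. An enzyme is used because the two methylene groups differ only by their position relative to the mirror plane.

**The ring (key disconnection).** Ketone 8 is cut at C3–C2' and C5–C6 into the bis-peroxyketal 3 and the acetone α,α'-dianion equivalent 6. Against the direct [3+2] constructions of the dioxolane from an alkene and a peroxycarbenium ion, this cut makes both quaternary centres at ring carbons that are already part of a peroxide, and it makes the cis relationship a geometric necessity, since a three-atom bridge across C3 and C5 of a dioxolane cannot be trans. The precursors are achiral and have five and three skeletal carbons. The forward reaction must form two C–C bonds at tertiary peroxycarbenium ions and must close the ring faster than a second molecule of 6 can add.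

**The building blocks.** Bis-ketal 3 comes from the bis-hemiketal 2, the adduct of acetylacetone 1 and hydrogen peroxide. The bis-nucleophile 6 comes from 1-(trimethylsilyl)propan-2-one 4 by kinetic enol silylation.

## Roads not taken

**Alternative 1:** The ring is cut at C3–C4 and O1–C5. A silylperoxy ketal of a four-carbon ketone, tert-butyl{3-methoxy-3-[(triethylsilyl)peroxy]butoxy}diphenylsilane A2, is ionised by SnCl4 to a peroxycarbenium ion at C3. The CH2 terminus of the chain alkene (6R)-6,8-dimethylnon-8-en-1-yl benzoate A3 adds to it, and the tertiary cation at C5 is captured by the peroxide oxygen with loss of silicon. The product is (3S,5R)-3-[2-(tert-butyldiphenylsilyloxy)ethyl]-5-[(2R)-7-(benzoyloxy)-2-methylheptyl]-3,5-dimethyl-1,2-dioxolane A1.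
- Merits: the annulation of silylperoxy ketals with 1,1-disubstituted alkenes is an established reaction type. The synthesis is convergent, and C7 arrives in A3 from a chiral building block without any enzyme.
- Weak points: the C5 cation is planar and each ring carbon carries a methyl and a CH2R group of similar size, so little cis/trans preference is to be expected. C7 is too remote to bias the absolute sense, so up to four stereoisomers with only remote differences would have to be separated. The C3 arm must also be desilylated and oxidised by two levels.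
- Comparison: this road is clearly shorter and rests on known chemistry, and in that respect it is better. The chosen plan sets against it that the cis relationship is enforced by ring closure and the absolute configuration by an enzyme, so no stereoisomer separation is designed in.

**Alternative 2:** The two C–O bonds are cut and O2 is inserted into the C3–C5 bond of a vinylcyclopropane, tert-butyl{[(6R)-7-(2-ethenyl-1,2-dimethylcyclopropyl)-6-methylheptyl]oxy}diphenylsilane A5. A phenylselenyl radical from (C6H5Se)2 and light adds to the vinyl group, the ring opens to the tertiary C5 radical, O2 is captured, and the peroxyl radical closes onto C3 with loss of the selenyl radical. The product is (3R,5R)-3-ethenyl-3,5-dimethyl-5-[(2R)-7-(tert-butyldiphenylsilyloxy)-2-methylheptyl]-1,2-dioxolane A4.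
- Merits: neutral radical-chain conditions, oxygen taken from air, a known reaction type, and a useful cis preference in 3,5-disubstituted cases.
- Weak points: with a methyl on each ring carbon the chair-like preference of the peroxyl cyclisation is eroded. Both cyclopropane stereocentres are erased on ring opening, so the ring configuration relative to C7 is not controlled. A5 itself needs a stereorandom cyclopropanation of a tetrasubstituted pattern. The vinyl group must then be turned into CH2CO2H by anti-Markovnikov hydration and oxidation in the presence of the peroxide.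
- Comparison: the oxygenation step itself is better precedented than the key step chosen here. The chosen plan answers with defined relative and absolute configuration and with an acid arm that comes out of the desymmetrisation at the right oxidation level.

**Alternative 3:** The ring is cut at C4–C5 and O2–C3. The silylperoxy ketal of the complete chain ketone, (6R)-8-methoxy-6-methyl-8-[(triethylsilyl)peroxy]nonyl benzoate A7, is ionised by SnCl4 at C5. Methyl 3-methylbut-3-enoate A8 adds through its CH2 terminus, and the cation at C3 is captured by the distal peroxide oxygen. The product is methyl 2-[(3R,5R)-5-[(2R)-7-(benzoyloxy)-2-methylheptyl]-3,5-dimethyl-1,2-dioxolan-3-yl]acetate A6.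
- Merits: this is the most direct road. A6 carries the acetate arm at the final oxidation level, and benzoate removal and oxidation would convert it into aldehyde 20 of the present route, many steps earlier than here.
- Weak points: the cation at C3 is flanked by CH2CO2CH3 and can lose a proton to a conjugated enoate in competition with peroxide capture. The alkene A8 is a weak nucleophile. The stereochemical problem is the same as in Alternative 1: cis/trans and absolute sense relative to C7 are uncontrolled, so A6 would be one of up to four isomers.
- Comparison: in step count and precedent this road is superior. The chosen plan is longer and its central step is unproven, but it is the only one of the four in which all three stereocentres are set by design.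

Key step: step 4

## Route

Assumption: the Baeyer–Villiger monooxygenase of step 5 and the ene-reductase of step 9 are taken from panels in which both enantiopreferences occur, so the sense needed here can be selected by screening. Compounds 2, 3 and 8 are small peroxides and are handled in solution on small scale.

Step 1
Reactants: 1 acetylacetone (pentane-2,4-dione)
Product: 2 3,5-dimethyl-1,2-dioxolane-3,5-diol (cis/trans mixture)
Conditions: 30% aq. H2O2 (1.0 equiv), 0 °C → rt
Reagents that add atoms: hydrogen peroxide, OO
Why: Double addition of hydrogen peroxide to the 1,3-diketone (perhemiketal formation, then 5-exo closure onto the second carbonyl) gives the cyclic peroxy bis-hemiketal, a known adduct; one equivalent of peroxide avoids hydroperoxy by-products.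

Step 2
Reactants: 2 3,5-dimethyl-1,2-dioxolane-3,5-diol
Product: 3 3,5-dimethoxy-3,5-dimethyl-1,2-dioxolane (cis/trans mixture)
Conditions: MeOH, camphorsulfonic acid (cat.), 3 Å molecular sieves, 0 °C → rt
Reagents that add atoms: methanol, CO
Why: Acid-catalysed ketalisation of a peroxy hemiketal through the same peroxycarbenium ion that step 4 uses; the large excess of methanol and the absence of free hydrogen peroxide should favour the bis-methyl ketal, and the diastereomer ratio is irrelevant because both centres are ionised later.

Step 3
Reactants: 4 1-(trimethylsilyl)propan-2-one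
Product: 6 2-(trimethylsilyloxy)allyltrimethylsilane (trimethyl{[3-(trimethylsilyl)prop-1-en-2-yl]oxy}silane), via lithium enolate 5 (not isolated)
Conditions: LiN(iPr)2, THF, −78 °C; Me3SiCl, −78 °C → rt
Reagents that add atoms: chlorotrimethylsilane, C[Si](C)(C)Cl
Why: Kinetic deprotonation by the hindered amide takes place at the unencumbered methyl group, not at the silyl-bearing methylene, and O-silylation of the enolate gives the 2-silyloxyallylsilane, a known acetone α,α'-dianion equivalent.

Step 4
Reactants: 3 3,5-dimethoxy-3,5-dimethyl-1,2-dioxolane; 6 2-(trimethylsilyloxy)allyltrimethylsilane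
Product: 8 (1R,5S)-1,5-dimethyl-6,7-dioxabicyclo[3.2.1]octan-3-one (meso), via silyl enol ether 7 (not isolated)
Conditions: Me3SiOSO2CF3 (0.3 equiv), CH2Cl2 (0.01 M), slow addition of 6 (1.0 equiv), −78 °C → −40 °C; Et3N quench at −78 °C
Reagents that add atoms: none
Why: Proposed new method: Me3SiOSO2CF3 ionises one ketal of 3 to a peroxycarbenium ion, which is attacked by the CH2= terminus of 6 (allylsilane reactivity) with loss of the carbon-bound silyl group to give silyl enol ether 7; ionisation of the second ketal then lets the enol ether carbon add intramolecularly, and release of the oxygen-bound silyl group regenerates the acid, so it is needed only in substoichiometric amount. The closest known reaction types are the Lewis acid substitution of 3-alkoxy-1,2-dioxolanes by allylsilanes and silyl enol ethers and the double annulation of bis-acetals with 1,3-bis-nucleophiles to oxa-bridged cycloalkanones; new here is a bis-peroxyketal as the 1,3-bis-electrophile. The carbocycle C3–C2'–C1'–C6–C5–C4 closes in a 6-(enolendo)-exo-trig mode, a favoured mode: both enol carbons end up in the new ring and the C=O+ bond of the peroxycarbenium ion lies outside it. The first C–C bond sets its quaternary centre without control, but the second centre is created at a planar cation that the three-atom tether can reach only from the face carrying it, so the two centres are cis and the only bicyclic product is meso 8, whichever diastereomer of 3 and whichever ketal reacts first. The step needs ring closure to outrun a second intermolecular attack, which 1:1 stoichiometry, slow addition of 6 and high dilution secure. It also needs C–C bond formation to outrun Lewis acid cleavage of the O–O bond, which is favoured by the low temperature and by a ditertiary peroxide without α-hydrogen. The cold amine quench is used because 8 is a β-peroxy ketone that could open by elimination if left with acid or warmed with base.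

Step 5
Reactants: 8 (1R,5S)-1,5-dimethyl-6,7-dioxabicyclo[3.2.1]octan-3-one
Product: 9 (1S,6R)-1,6-dimethyl-3,7,8-trioxabicyclo[4.2.1]nonan-4-one
Conditions: Baeyer–Villiger monooxygenase (cyclohexanone monooxygenase or an enantiocomplementary enzyme, isolated, chosen by screening), NADP+ (cat.), glucose, glucose dehydrogenase, air, phosphate buffer pH 7.5, 25 °C
Reagents that add atoms: dioxygen, O=O
Why: Enzymatic Baeyer–Villiger desymmetrisation of a meso bridged cyclohexanone, a known use of these flavoenzymes: the flavin peroxide adds to the carbonyl and the active site lets only one of the two enantiotopic methylene groups migrate (here C4 of 8, the one on the S-configured bridgehead, which is C6 of the target). No new stereocentre is formed, but the absolute configuration of C3 and C5 is fixed; neutral pH spares the β-peroxy ketone.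

Step 6
Reactants: 9 (1S,6R)-1,6-dimethyl-3,7,8-trioxabicyclo[4.2.1]nonan-4-one
Product: 10 methyl 2-[(3R,5S)-5-(hydroxymethyl)-3,5-dimethyl-1,2-dioxolan-3-yl]acetate
Conditions: MeOH, camphorsulfonic acid (cat.), rt; NaHCO3 before concentration
Reagents that add atoms: methanol, CO
Why: Acid-catalysed transesterification opens the bridged seven-membered lactone to the hydroxy ester; acid is chosen over alkoxide so that neither an ester enolate (loss of the peroxide from C3) nor a β-peroxy alkoxide (Grob-type fragmentation) is formed.

Step 7
Reactants: 10 methyl 2-[(3R,5S)-5-(hydroxymethyl)-3,5-dimethyl-1,2-dioxolan-3-yl]acetate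
Product: 11 methyl 2-[(3R,5S)-5-formyl-3,5-dimethyl-1,2-dioxolan-3-yl]acetate
Conditions: Dess–Martin periodinane, CH2Cl2, 0 °C → rt
Reagents that add atoms: none
Why: Dess–Martin oxidation of a neopentyl-type primary alcohol under non-basic conditions; the aldehyde has no α-hydrogen, so it cannot epimerise, and it is used without storage because α-peroxy aldehydes are cleaved by nucleophiles.

Step 8
Reactants: 11 methyl 2-[(3R,5S)-5-formyl-3,5-dimethyl-1,2-dioxolan-3-yl]acetate; 12 2-(triphenyl-λ5-phosphanylidene)propanal
Product: 13 methyl 2-[(3R,5S)-3,5-dimethyl-5-[(1E)-2-methyl-3-oxoprop-1-en-1-yl]-1,2-dioxolan-3-yl]acetate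
Conditions: toluene, 60 °C
Reagents that add atoms: none
Why: Wittig olefination with a stabilised formyl ylide forms C6=C7 with E geometry (thermodynamic control of the oxaphosphetane); the reagent is neutral, is no free phosphine and generates no free alkoxide next to the peroxide.

Step 9
Reactants: 13 methyl 2-[(3R,5S)-3,5-dimethyl-5-[(1E)-2-methyl-3-oxoprop-1-en-1-yl]-1,2-dioxolan-3-yl]acetate
Product: 14 methyl 2-[(3R,5R)-3,5-dimethyl-5-[(2S)-2-methyl-3-oxopropyl]-1,2-dioxolan-3-yl]acetate
Conditions: ene-reductase of the Old Yellow Enzyme family (chosen by screening for the 2S aldehyde), NADP+ (cat.), glucose, glucose dehydrogenase, phosphate buffer pH 7.0/tert-butyl methyl ether, 25 °C; product extracted and used at once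
Reagents that add atoms: none
Why: Biocatalytic conjugate reduction of an (E)-2-methyl enal, a standard substrate class: the reduced flavin delivers hydride to C6 and an active-site tyrosine protonates C7 from the opposite face, so C7 is set by the enzyme alone (2S here, which becomes 2R once C8 is a methylene). The two-phase system and short contact time limit racemisation of the α-methyl aldehyde.

Step 10
Reactants: 15 2-(3-chloropropyl)-1,3-dioxolane
Product: 16 [3-(1,3-dioxolan-2-yl)propyl]triphenylphosphonium iodide
Conditions: PPh3, NaI, MeCN, reflux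
Reagents that add atoms: triphenylphosphine, c1ccc(cc1)P(c1ccccc1)c1ccccc1; sodium iodide, [Na+].[I-]
Why: Finkelstein exchange to the iodide followed by SN2 quaternisation of triphenylphosphine at a primary carbon.

Step 11
Reactants: 14 methyl 2-[(3R,5R)-3,5-dimethyl-5-[(2S)-2-methyl-3-oxopropyl]-1,2-dioxolan-3-yl]acetate; 16 [3-(1,3-dioxolan-2-yl)propyl]triphenylphosphonium iodide
Product: 18 methyl 2-[(3R,5R)-5-[(2S,3Z)-6-(1,3-dioxolan-2-yl)-2-methylhex-3-en-1-yl]-3,5-dimethyl-1,2-dioxolan-3-yl]acetate (mainly 3Z), via phosphorus ylide 17 (not isolated)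
Conditions: 16, KN(SiMe3)2 (0.95 equiv relative to 16), THF, −78 °C → 0 °C; then 14, −78 °C → 0 °C
Reagents that add atoms: none
Why: Wittig olefination with a non-stabilised ylide forms C8=C9; addition to the aldehyde at −78 °C is much faster than enolisation of the α-methyl aldehyde or of the ester, no excess base is present, and the alkene geometry does not matter because the double bond is reduced next.

Step 12
Reactants: 18 methyl 2-[(3R,5R)-5-[(2S,3Z)-6-(1,3-dioxolan-2-yl)-2-methylhex-3-en-1-yl]-3,5-dimethyl-1,2-dioxolan-3-yl]acetate
Product: 19 methyl 2-[(3R,5R)-5-[(2R)-6-(1,3-dioxolan-2-yl)-2-methylhexyl]-3,5-dimethyl-1,2-dioxolan-3-yl]acetate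
Conditions: 2-nitrobenzenesulfonyl hydrazide, Et3N, CH2Cl2, rt
Reagents that add atoms: none
Why: Diimide reduction: concerted syn transfer of two hydrogens to the unhindered disubstituted alkene, a method long used on unsaturated peroxides because it leaves the O–O bond untouched; no other C=C bond is present at this stage, and the C7 descriptor changes to R only through the priority change.

Step 13
Reactants: 19 methyl 2-[(3R,5R)-5-[(2R)-6-(1,3-dioxolan-2-yl)-2-methylhexyl]-3,5-dimethyl-1,2-dioxolan-3-yl]acetate
Product: 20 methyl 2-[(3R,5R)-3,5-dimethyl-5-[(2R)-2-methyl-7-oxoheptyl]-1,2-dioxolan-3-yl]acetate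
Conditions: 1 M aq. HCl, THF, rt
Reagents that add atoms: water, O
Why: Acid-catalysed acetal hydrolysis; the ditertiary dialkyl peroxide and the methyl ester are stable to dilute aqueous acid at room temperature.

Step 14
Reactants: 21 (4E)-5-phenylpent-4-en-1-ol
Product: 22 1-phenyl-5-{[(4E)-5-phenylpent-4-en-1-yl]sulfanyl}-1H-tetrazole
Conditions: 1-phenyl-1H-tetrazole-5-thiol, PPh3, diisopropyl azodicarboxylate, THF, 0 °C → rt
Reagents that add atoms: 1-phenyl-1H-tetrazole-5-thiol, Sc1nnnn1c1ccccc1
Why: Mitsunobu thioetherification of a primary alcohol with an acidic heteroaryl thiol.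

Step 15
Reactants: 22 1-phenyl-5-{[(4E)-5-phenylpent-4-en-1-yl]sulfanyl}-1H-tetrazole
Product: 23 1-phenyl-5-{[(4E)-5-phenylpent-4-en-1-yl]sulfonyl}-1H-tetrazole
Conditions: 30% aq. H2O2, (NH4)6Mo7O24·4H2O (cat.), EtOH, 0 °C → rt
Reagents that add atoms: hydrogen peroxide, OO
Why: Molybdate-catalysed oxidation of sulfide to sulfone, which is chemoselective for sulfur in the presence of an unactivated styrenyl alkene.

Step 16
Reactants: 20 methyl 2-[(3R,5R)-3,5-dimethyl-5-[(2R)-2-methyl-7-oxoheptyl]-1,2-dioxolan-3-yl]acetate; 23 1-phenyl-5-{[(4E)-5-phenylpent-4-en-1-yl]sulfonyl}-1H-tetrazole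
Product: 25 methyl 2-[(3R,5R)-3,5-dimethyl-5-[(2R,7E,11E)-2-methyl-12-phenyldodeca-7,11-dien-1-yl]-1,2-dioxolan-3-yl]acetate, via potassium sulfonyl carbanion 24 (not isolated)
Conditions: 23 (1.3 equiv), KN(SiMe3)2 (1.2 equiv), 1,2-dimethoxyethane, −60 °C; then 20, −60 °C → rt
Reagents that add atoms: none
Why: Julia–Kocienski olefination: addition of the metalated phenyltetrazolyl sulfone to the unbranched aldehyde, Smiles rearrangement and anti elimination of SO2 and tetrazololate give the E alkene, the usual outcome with potassium counter-ion in dimethoxyethane. The base is used up by the excess sulfone before 20 is added, so the β-peroxy ester meets only the weakly basic sulfonyl carbanion.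

Step 17
Reactants: 25 methyl 2-[(3R,5R)-3,5-dimethyl-5-[(2R,7E,11E)-2-methyl-12-phenyldodeca-7,11-dien-1-yl]-1,2-dioxolan-3-yl]acetate
Product: 27 2-[(3R,5R)-3,5-dimethyl-5-[(2R,7E,11E)-2-methyl-12-phenyldodeca-7,11-dien-1-yl]-1,2-dioxolan-3-yl]acetic acid (the target), via lithium carboxylate 26 (not isolated)
Conditions: LiOH, THF/H2O, 0 °C → rt; 1 M HCl to pH 3
Reagents that add atoms: lithium hydroxide, [Li+].[OH-]
Why: Saponification of the methyl ester; hydroxide attacks the ester carbonyl faster than it deprotonates C2', and 1,2-dioxolane-3-acetates of this type are known to survive cold aqueous lithium hydroxide.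

## Compound list

1 | acetylacetone (pentane-2,4-dione) | CC(=O)CC(C)=O | starting material
2 | 3,5-dimethyl-1,2-dioxolane-3,5-diol (cis/trans mixture) | CC1(O)CC(C)(O)OO1 | intermediate
3 | 3,5-dimethoxy-3,5-dimethyl-1,2-dioxolane (cis/trans mixture) | COC1(C)CC(C)(OC)OO1 | intermediate
4 | 1-(trimethylsilyl)propan-2-one | CC(=O)C[Si](C)(C)C | starting material
5 | lithium 3-(trimethylsilyl)prop-1-en-2-olate | [Li+].[O-]C(=C)C[Si](C)(C)C | intermediate (not isolated)
6 | 2-(trimethylsilyloxy)allyltrimethylsilane (trimethyl{[3-(trimethylsilyl)prop-1-en-2-yl]oxy}silane) | C=C(C[Si](C)(C)C)O[Si](C)(C)C | intermediate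
7 | 3-methoxy-3,5-dimethyl-5-{2-[(trimethylsilyl)oxy]prop-2-en-1-yl}-1,2-dioxolane (diastereomer mixture) | COC1(C)CC(C)(CC(=C)O[Si](C)(C)C)OO1 | intermediate (not isolated)
8 | (1R,5S)-1,5-dimethyl-6,7-dioxabicyclo[3.2.1]octan-3-one (meso) | O=C1C[C@]2(C)C[C@](C)(C1)OO2 | intermediate
9 | (1S,6R)-1,6-dimethyl-3,7,8-trioxabicyclo[4.2.1]nonan-4-one | O=C1OC[C@]2(C)C[C@](C)(C1)OO2 | intermediate
10 | methyl 2-[(3R,5S)-5-(hydroxymethyl)-3,5-dimethyl-1,2-dioxolan-3-yl]acetate | OC[C@]1(C)C[C@](C)(CC(=O)OC)OO1 | intermediate
11 | methyl 2-[(3R,5S)-5-formyl-3,5-dimethyl-1,2-dioxolan-3-yl]acetate | O=C[C@]1(C)C[C@](C)(CC(=O)OC)OO1 | intermediate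
12 | 2-(triphenyl-λ5-phosphanylidene)propanal | CC(C=O)=P(c1ccccc1)(c1ccccc1)c1ccccc1 | starting material
13 | methyl 2-[(3R,5S)-3,5-dimethyl-5-[(1E)-2-methyl-3-oxoprop-1-en-1-yl]-1,2-dioxolan-3-yl]acetate | O=C/C(C)=C/[C@]1(C)C[C@](C)(CC(=O)OC)OO1 | intermediate
14 | methyl 2-[(3R,5R)-3,5-dimethyl-5-[(2S)-2-methyl-3-oxopropyl]-1,2-dioxolan-3-yl]acetate | O=C[C@@H](C)C[C@]1(C)C[C@](C)(CC(=O)OC)OO1 | intermediate
15 | 2-(3-chloropropyl)-1,3-dioxolane | ClCCCC1OCCO1 | starting material
16 | [3-(1,3-dioxolan-2-yl)propyl]triphenylphosphonium iodide | [I-].C1COC(CCC[P+](c2ccccc2)(c2ccccc2)c2ccccc2)O1 | intermediate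
17 | [3-(1,3-dioxolan-2-yl)propylidene]triphenyl-λ5-phosphane | C1COC(CCC=P(c2ccccc2)(c2ccccc2)c2ccccc2)O1 | intermediate (not isolated)
18 | methyl 2-[(3R,5R)-5-[(2S,3Z)-6-(1,3-dioxolan-2-yl)-2-methylhex-3-en-1-yl]-3,5-dimethyl-1,2-dioxolan-3-yl]acetate | C1COC(O1)CC/C=C\[C@@H](C)C[C@]2(C)C[C@](C)(CC(=O)OC)OO2 | intermediate
19 | methyl 2-[(3R,5R)-5-[(2R)-6-(1,3-dioxolan-2-yl)-2-methylhexyl]-3,5-dimethyl-1,2-dioxolan-3-yl]acetate | C1COC(O1)CCCC[C@@H](C)C[C@]2(C)C[C@](C)(CC(=O)OC)OO2 | intermediate
20 | methyl 2-[(3R,5R)-3,5-dimethyl-5-[(2R)-2-methyl-7-oxoheptyl]-1,2-dioxolan-3-yl]acetate | O=CCCCC[C@@H](C)C[C@]1(C)C[C@](C)(CC(=O)OC)OO1 | intermediate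
21 | (4E)-5-phenylpent-4-en-1-ol | OCCC/C=C/c1ccccc1 | starting material
22 | 1-phenyl-5-{[(4E)-5-phenylpent-4-en-1-yl]sulfanyl}-1H-tetrazole | c1ccccc1/C=C/CCCSc1nnnn1-c1ccccc1 | intermediate
23 | 1-phenyl-5-{[(4E)-5-phenylpent-4-en-1-yl]sulfonyl}-1H-tetrazole | O=S(=O)(CCC/C=C/c1ccccc1)c1nnnn1-c1ccccc1 | intermediate
24 | potassium (4E)-5-phenyl-1-[(1-phenyl-1H-tetrazol-5-yl)sulfonyl]pent-4-en-1-ide | [K+].[CH-](CC/C=C/c1ccccc1)S(=O)(=O)c1nnnn1-c1ccccc1 | intermediate (not isolated)
25 | methyl 2-[(3R,5R)-3,5-dimethyl-5-[(2R,7E,11E)-2-methyl-12-phenyldodeca-7,11-dien-1-yl]-1,2-dioxolan-3-yl]acetate | C[C@H](CCCC/C=C/CC/C=C/c1ccccc1)C[C@]1(C)C[C@](C)(CC(=O)OC)OO1 | intermediate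
26 | lithium 2-[(3R,5R)-3,5-dimethyl-5-[(2R,7E,11E)-2-methyl-12-phenyldodeca-7,11-dien-1-yl]-1,2-dioxolan-3-yl]acetate | [Li+].C[C@H](CCCC/C=C/CC/C=C/c1ccccc1)C[C@]1(C)C[C@](C)(CC(=O)[O-])OO1 | intermediate (not isolated)
27 | 2-[(3R,5R)-3,5-dimethyl-5-[(2R,7E,11E)-2-methyl-12-phenyldodeca-7,11-dien-1-yl]-1,2-dioxolan-3-yl]acetic acid | C[C@H](CCCC/C=C/CC/C=C/c1ccccc1)C[C@]1(C)C[C@](C)(CC(=O)O)OO1 | target

## Step count and risks

Total: 17 steps. Longest linear sequence: 13 steps from 1 to 27 (steps 1, 2, 4–9, 11–13, 16, 17); steps 3, 10, 14 and 15 prepare the partners 6, 16 and 23.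

**Step 4 (key step, without direct precedent).**
- What may go wrong: after the first substitution a second molecule of 6 may add to the remaining ketal faster than the tethered enol ether closes, giving 2:1 adducts and oligomers. The Lewis acid may instead trigger heterolysis of the O–O bond or proton loss from C4 of the peroxycarbenium ion. The product may also open by β-elimination if the quench is late.
- Fallback from known reactions only, setting out from 3 and returning at 10: one ketal of 3 is substituted with 1-(tert-butyldimethylsilyloxy)-1-methoxyethene under Me3SiOSO2CF3 catalysis to give methyl 2-(5-methoxy-3,5-dimethyl-1,2-dioxolan-3-yl)acetate F1. The second ketal is substituted with 2-(trimethylsilyloxy)propene under the same catalysis, and the cis isomer is separated by chromatography as racemic methyl 2-[(3R,5S)-3,5-dimethyl-5-(2-oxopropyl)-1,2-dioxolan-3-yl]acetate F2. Baeyer–Villiger oxidation of the methyl ketone with 3-chloroperbenzoic acid (the CH2 group migrates in preference to CH3) gives racemic methyl 2-[(3R,5S)-5-(acetoxymethyl)-3,5-dimethyl-1,2-dioxolan-3-yl]acetate F3. Lipase-catalysed enantioselective hydrolysis of the primary acetate at pH 7 then releases 10; if the lipase prefers the antipode, the acetate that is left is methanolysed under acid instead. This gives up the ring-enforced cis relationship and half of the material, but every step is an established type.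

**Step 5.**
- What may go wrong: the monooxygenase may fail to bind the compact bridged peroxide or may select the wrong enantiotopic methylene. Reducing components of the system may cleave the O–O bond, and the β-peroxy ketone may slowly open in buffer.
- Fallback, setting out from 8 and returning at 11: desymmetrisation is moved from oxygen insertion to enolisation. Lithium bis[(1R)-1-phenylethyl]amide (or its enantiomer, whichever removes the C6 proton) with Me3SiCl present from the start, THF, −100 °C, gives {[(1S,5R)-1,5-dimethyl-6,7-dioxabicyclo[3.2.1]oct-2-en-3-yl]oxy}trimethylsilane F4, the enolate being silylated before it can expel the peroxide. Ozonolysis (O3, CH2Cl2/MeOH, −78 °C; Me2S) cleaves C1'=C6 to 2-[(3R,5S)-5-formyl-3,5-dimethyl-1,2-dioxolan-3-yl]acetic acid F5. Esterification with (trimethylsilyl)diazomethane in methanol gives 11, which also saves steps 6 and 7.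

**Step 9.**
- What may go wrong: the neopentyl-like, fully substituted β-substituent may not fit the active site. The product aldehyde may racemise in buffer before extraction, and the reduced flavin may transfer electrons to the peroxide.
- Fallback, setting out from 11 and returning at 14: C7 is set by an auxiliary instead of an enzyme. Wittig reaction of 11 with (4S)-4-benzyl-3-[2-(triphenyl-λ5-phosphanylidene)acetyl]-1,3-oxazolidin-2-one gives methyl 2-[(3R,5S)-5-{(1E)-3-[(4S)-4-benzyl-2-oxo-1,3-oxazolidin-3-yl]-3-oxoprop-1-en-1-yl}-3,5-dimethyl-1,2-dioxolan-3-yl]acetate F6. Diimide reduction gives methyl 2-[(3R,5R)-5-{3-[(4S)-4-benzyl-2-oxo-1,3-oxazolidin-3-yl]-3-oxopropyl}-3,5-dimethyl-1,2-dioxolan-3-yl]acetate F7. Enolisation of the imide (more acidic than the ester) with NaN(SiMe3)2 at −78 °C and methylation with iodomethane anti to the benzyl group gives methyl 2-[(3R,5R)-5-{(2S)-3-[(4S)-4-benzyl-2-oxo-1,3-oxazolidin-3-yl]-2-methyl-3-oxopropyl}-3,5-dimethyl-1,2-dioxolan-3-yl]acetate F8. LiBH4/MeOH at 0 °C reduces the imide ahead of the methyl ester to methyl 2-[(3R,5R)-5-[(2S)-3-hydroxy-2-methylpropyl]-3,5-dimethyl-1,2-dioxolan-3-yl]acetate F9, and Dess–Martin oxidation gives 14.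

**Step 8.**
- What may go wrong: the stabilised ylide may add too slowly to the hindered α-quaternary aldehyde, and the heating then needed may decompose the α-peroxy aldehyde.
- Fallback, setting out from 11 and returning at 13: the C6=C7 bond is made by condensation instead of olefination. Propanal, activated as its enamine by pyrrolidine/propanoic acid at room temperature, adds to the non-enolisable aldehyde 11 to give methyl 2-[(3R,5S)-5-(1-hydroxy-2-methyl-3-oxopropyl)-3,5-dimethyl-1,2-dioxolan-3-yl]acetate F10, which loses water under the same conditions to give the E enal 13.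

**Step 2.**
- What may go wrong: under acid the bis-hemiketal may redistribute hydrogen peroxide and form bridged tetraoxanes or oligomeric peroxides instead of the simple bis-methyl ketal.
- Fallback, setting out from 2 and returning at 8: the hydroxyl groups are capped without acid by N,O-bis(trimethylsilyl)acetamide in CH2Cl2 to give 3,5-dimethyl-3,5-bis(trimethylsilyloxy)-1,2-dioxolane F11. F11 takes the place of 3 in step 4, with siloxy instead of methoxy as the group that leaves on ionisation.

## Further compounds

F1 | step 4 | methyl 2-(5-methoxy-3,5-dimethyl-1,2-dioxolan-3-yl)acetate (diastereomer mixture) | COC(=O)CC1(C)CC(C)(OC)OO1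
F2 | step 4 | methyl 2-[(3R,5S)-3,5-dimethyl-5-(2-oxopropyl)-1,2-dioxolan-3-yl]acetate (racemic, cis; one enantiomer drawn) | CC(=O)C[C@]1(C)C[C@](C)(CC(=O)OC)OO1
F3 | step 4 | methyl 2-[(3R,5S)-5-(acetoxymethyl)-3,5-dimethyl-1,2-dioxolan-3-yl]acetate (racemic, cis; one enantiomer drawn) | CC(=O)OC[C@]1(C)C[C@](C)(CC(=O)OC)OO1
F4 | step 5 | {[(1S,5R)-1,5-dimethyl-6,7-dioxabicyclo[3.2.1]oct-2-en-3-yl]oxy}trimethylsilane | C[Si](C)(C)OC1=C[C@]2(C)C[C@](C)(C1)OO2
F5 | step 5 | 2-[(3R,5S)-5-formyl-3,5-dimethyl-1,2-dioxolan-3-yl]acetic acid | O=C[C@]1(C)C[C@](C)(CC(=O)O)OO1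
F6 | step 9 | methyl 2-[(3R,5S)-5-{(1E)-3-[(4S)-4-benzyl-2-oxo-1,3-oxazolidin-3-yl]-3-oxoprop-1-en-1-yl}-3,5-dimethyl-1,2-dioxolan-3-yl]acetate | O=C(/C=C/[C@]1(C)C[C@](C)(CC(=O)OC)OO1)N1[C@@H](Cc2ccccc2)COC1=O
F7 | step 9 | methyl 2-[(3R,5R)-5-{3-[(4S)-4-benzyl-2-oxo-1,3-oxazolidin-3-yl]-3-oxopropyl}-3,5-dimethyl-1,2-dioxolan-3-yl]acetate | O=C(CC[C@]1(C)C[C@](C)(CC(=O)OC)OO1)N1[C@@H](Cc2ccccc2)COC1=O
F8 | step 9 | methyl 2-[(3R,5R)-5-{(2S)-3-[(4S)-4-benzyl-2-oxo-1,3-oxazolidin-3-yl]-2-methyl-3-oxopropyl}-3,5-dimethyl-1,2-dioxolan-3-yl]acetate | O=C([C@@H](C)C[C@]1(C)C[C@](C)(CC(=O)OC)OO1)N1[C@@H](Cc2ccccc2)COC1=O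
F9 | step 9 | methyl 2-[(3R,5R)-5-[(2S)-3-hydroxy-2-methylpropyl]-3,5-dimethyl-1,2-dioxolan-3-yl]acetate | OC[C@@H](C)C[C@]1(C)C[C@](C)(CC(=O)OC)OO1
F10 | step 8 | methyl 2-[(3R,5S)-5-(1-hydroxy-2-methyl-3-oxopropyl)-3,5-dimethyl-1,2-dioxolan-3-yl]acetate (mixture at the two new centres) | O=CC(C)C(O)[C@]1(C)C[C@](C)(CC(=O)OC)OO1
F11 | step 2 | 3,5-dimethyl-3,5-bis(trimethylsilyloxy)-1,2-dioxolane (cis/trans mixture) | C[Si](C)(C)OC1(C)CC(C)(O[Si](C)(C)C)OO1
A1 | alternative 1 | (3S,5R)-3-[2-(tert-butyldiphenylsilyloxy)ethyl]-5-[(2R)-7-(benzoyloxy)-2-methylheptyl]-3,5-dimethyl-1,2-dioxolane | C[C@H](CCCCCOC(=O)c1ccccc1)C[C@]1(C)C[C@](C)(CCO[Si](c2ccccc2)(c3ccccc3)C(C)(C)C)OO1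
A2 | alternative 1 | tert-butyl{3-methoxy-3-[(triethylsilyl)peroxy]butoxy}diphenylsilane | COC(C)(CCO[Si](c1ccccc1)(c1ccccc1)C(C)(C)C)OO[Si](CC)(CC)CC
A3 | alternative 1 | (6R)-6,8-dimethylnon-8-en-1-yl benzoate | C=C(C)C[C@H](C)CCCCCOC(=O)c1ccccc1
A4 | alternative 2 | (3R,5R)-3-ethenyl-3,5-dimethyl-5-[(2R)-7-(tert-butyldiphenylsilyloxy)-2-methylheptyl]-1,2-dioxolane | C[C@H](CCCCCO[Si](c1ccccc1)(c2ccccc2)C(C)(C)C)C[C@]3(C)C[C@](C)(C=C)OO3
A5 | alternative 2 | tert-butyl{[(6R)-7-(2-ethenyl-1,2-dimethylcyclopropyl)-6-methylheptyl]oxy}diphenylsilane (ring stereoisomers) | C[C@H](CCCCCO[Si](c1ccccc1)(c1ccccc1)C(C)(C)C)CC1(C)CC1(C)C=C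
A6 | alternative 3 | methyl 2-[(3R,5R)-5-[(2R)-7-(benzoyloxy)-2-methylheptyl]-3,5-dimethyl-1,2-dioxolan-3-yl]acetate | C[C@H](CCCCCOC(=O)c1ccccc1)C[C@]1(C)C[C@](C)(CC(=O)OC)OO1
A7 | alternative 3 | (6R)-8-methoxy-6-methyl-8-[(triethylsilyl)peroxy]nonyl benzoate | COC(C)(C[C@H](C)CCCCCOC(=O)c1ccccc1)OO[Si](CC)(CC)CC
A8 | alternative 3 | methyl 3-methylbut-3-enoate | C=C(C)CC(=O)OC
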